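**Retrosynthetic overview**
1. Target 29 ← desilylation of 28; the eleven-membered ring is closed last by an intramolecular Nozaki–Hiyama–Kishi coupling (vinyl iodide C6 + side-chain aldehyde), which also creates the allylic carbinol.
2. Iodo-diacetate 25 ← enone 20 by α'-hydroxylation, α-iodination and hydroxyl-directed reduction (trans-4,5-diol).
3. Enone 20 ← ketone 13 + alkenyl bromide 9: alkenylcerium addition, then palladium–formate reductive allylic transposition (sets C1–H, gives the exocyclic methylene), then enone unveiling.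
4. cis-Hydrindanone 13 ← 3-methylcyclopent-2-enone 12 + silyloxydiene 11 by the proposed catalytic asymmetric Diels–Alder reaction (quaternary C3a and C7a).
5. Bromide 9 ← 2-bromoallyl alcohol by Johnson–Claisen rearrangement, anti-crotylation and hydroboration. Ring order: five-membered (bought) → six-membered (step 7) → eleven-membered (step 18).

Assumption: the SMILES is taken as the required absolute configuration, and for every chiral catalyst or reagent named, the antipode that gives the drawn configuration is the one used.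

Abbreviations: TBS = tert-butyldimethylsilyl; TES = triethylsilyl; "side chain S" = (5S,6R)-5,8-bis(TBS-oxy)-6-methyloct-1-en-2-yl. Core locants follow indene numbering (C1 carries the side chain, C3a the angular methyl, C7a the ring-fusion H).

**Fragment B (side chain)**

Step 1
Reactants: 1 2-bromoprop-2-en-1-ol; 2 triethyl orthoacetate
Product: 3 ethyl 4-bromopent-4-enoate
Conditions: 2 (5 equiv), EtCO2H (cat.), 140 °C, EtOH distilled off
Reagents that add atoms: none
Why: Johnson–Claisen rearrangement (orthoester exchange, then [3,3]-sigmatropic shift) gives the γ,δ-unsaturated ester with the 2-bromoalkene intact; no stereocentre is formed.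

Step 2
Reactants: 3 ethyl 4-bromopent-4-enoate
Product: 4 4-bromopent-4-en-1-ol
Conditions: i-Bu2AlH (2.5 equiv), CH2Cl2, −78 → 0 °C; aq. potassium sodium tartrate
Reagents that add atoms: none
Why: Hydride reduction of the ester to the primary alcohol; the vinyl bromide is inert at this temperature.

Step 3
Reactants: 4 4-bromopent-4-en-1-ol; 5 but-3-en-2-yl acetate (racemic)
Product: 6 (3R,4S)-7-bromo-3-methylocta-1,7-dien-4-ol
Conditions: [Ir(cod)Cl]2 (2.5 mol%), (R)-SEGPHOS (5 mol%), 4-cyano-3-nitrobenzoic acid (10 mol%), Cs2CO3 (20 mol%), 5 (2 equiv), K3PO4 (1 equiv), H2O (5 equiv), THF, 70 °C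
Reagents that add atoms: none
Why: Iridium-catalysed transfer-hydrogenative carbonyl crotylation from the alcohol oxidation level: the transient aldehyde is attacked by an (E)-σ-crotyliridium species through a closed chair transition state, which gives the anti adduct, and the chiral ligand fixes the aldehyde face (C4 S, C3 R).

Step 4
Reactants: 6 (3R,4S)-7-bromo-3-methylocta-1,7-dien-4-ol
Product: 8 (3R,4S)-7-bromo-3-methyloct-7-ene-1,4-diol, via B-alkyl-9-BBN adduct 7 (not isolated)
Conditions: 9-BBN-H (2.5 equiv), THF, 0 → 23 °C; then NaOH, H2O2, 0 °C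
Reagents that add atoms: hydrogen peroxide, OO
Why: Anti-Markovnikov hydroboration–oxidation; 9-BBN selects the monosubstituted vinyl group over the deactivated 2-bromoalkene, and both stereocentres are untouched.

Step 5
Reactants: 8 (3R,4S)-7-bromo-3-methyloct-7-ene-1,4-diol
Product: 9 (5S,6R)-2-bromo-5,8-bis(tert-butyldimethylsilyloxy)-6-methyloct-1-ene
Conditions: TBSOTf (2.4 equiv), 2,6-lutidine, CH2Cl2, 0 °C
Reagents that add atoms: tert-butyldimethylsilyl triflate, CC(C)(C)[Si](C)(C)OS(=O)(=O)C(F)(F)F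
Why: Silylation of both hydroxyls; the primary TBS ether can later be removed selectively in the presence of the secondary one.

**Fragment A (core) and assembly**

Step 6
Reactants: 10 (E)-pent-3-en-2-one
Product: 11 triethyl[(3E)-penta-1,3-dien-2-yloxy]silane
Conditions: TESOTf, Et3N, Et2O, 0 °C
Reagents that add atoms: triethylsilyl triflate, CC[Si](CC)(CC)OS(=O)(=O)C(F)(F)F
Why: Soft enolisation of the methyl ketone at CH3 gives the cross-conjugated 2-silyloxydiene with the (E)-alkene retained.

Step 7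
Reactants: 12 3-methylcyclopent-2-en-1-one; 11 triethyl[(3E)-penta-1,3-dien-2-yloxy]silane
Product: 13 (3aR,7S,7aS)-3a,7-dimethyl-5-(triethylsilyloxy)-2,3,3a,4,7,7a-hexahydro-1H-inden-1-one
Conditions: confined chiral imidodiphosphorimidate Brønsted acid (IDPi, 3 mol%, silylated in situ by 11), 11 (2.5 equiv), toluene, −40 → −20 °C; Et3N quench
Reagents that add atoms: none
Why: Proposed new method: catalytic enantioselective Diels–Alder reaction of a β-methyl cycloalkenone with an acyclic 2-silyloxydiene under silylium–imidodiphosphorimidate ion-pair catalysis, in which the acid is silylated by 11, the Et3Si+ Lewis acid activates 12 as a silyloxyallyl cation held in the chiral anion pocket, the nucleophilic CH2 terminus of the diene attacks the β-carbon (quaternary C3a) and the methyl-bearing terminus closes onto the α-carbon suprafacially (cis fusion, endo gives 7S, and C7 epimers converge in step 11), and silyl transfer to the next enone turns the cycle over; the closest known reaction types are silylium–IDPi-catalysed Diels–Alder and Mukaiyama–Michael reactions of unsaturated esters and chiral Lewis acid-catalysed Diels–Alder reactions of β-unsubstituted cycloalkenones with 2-silyloxydienes.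

Step 8
Reactants: 9 (5S,6R)-2-bromo-5,8-bis(tert-butyldimethylsilyloxy)-6-methyloct-1-ene; 13 the cis-hydrindanone
Product: 16 (1R,3aR,7S,7aS)-1-(side chain S)-3a,7-dimethyl-5-(triethylsilyloxy)-2,3,3a,4,7,7a-hexahydro-1H-inden-1-ol (OH trans to 7a-H), via alkenyllithium 14 (not isolated), via alkenylcerium dichloride 15 (not isolated)
Conditions: 9 (1.3 equiv), t-BuLi (2.6 equiv), Et2O, −78 °C; CeCl3, THF, −78 °C; 13, −78 °C; H2O
Reagents that add atoms: none
Why: Bromine–lithium exchange, transmetalation to cerium and 1,2-addition to the enolisable ketone on the convex face of the cis-fused bicycle (the face of the angular H and CH3), while the silyl enol ether masks the six-ring carbonyl.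

Step 9
Reactants: 16 the tertiary allylic alcohol
Product: 18 methyl carbonate of 16 [(1R)-1-(methoxycarbonyloxy) derivative], via lithium alkoxide 17 (not isolated)
Conditions: LiN(SiMe3)2, THF, −78 °C; ClCO2Me, −78 → 0 °C
Reagents that add atoms: methyl chloroformate, COC(=O)Cl
Why: O-acylation of the tertiary lithium alkoxide gives the ionisable allylic carbonate without touching the silyl enol ether.

Step 10
Reactants: 18 the tertiary allylic methyl carbonate
Product: 19 (1R,3aR,7R,7aR)-1-(side chain S)-3a,7-dimethyl-5-(triethylsilyloxy)-2,3,3a,4,7,7a-hexahydro-1H-indene (1-H, 7a-H and 3a-CH3 all cis)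
Conditions: Pd(OAc)2 (5 mol%), n-Bu3P (20 mol%), HCO2H (3 equiv), Et3N (4 equiv), THF, 40 °C
Reagents that add atoms: none
Why: Tsuji palladium–formate reductive allylic transposition: zerovalent palladium ionises the carbonate anti (palladium on the convex face, which is also the less hindered face after π–σ–π equilibration), formate gives a palladium hydride that is delivered to the more substituted ring terminus, setting C1–H cis to 7a-H and leaving the 1,1-disubstituted exocyclic alkene.

Step 11
Reactants: 19 the silyl enol ether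
Product: 20 (1R,3aR,7aR)-1-(side chain S)-3a,7-dimethyl-1,2,3,3a,4,7a-hexahydro-5H-inden-5-one
Conditions: IBX, 4-methoxypyridine N-oxide, DMSO, 23 °C
Reagents that add atoms: none
Why: IBX dehydrogenation of a silyl enol ether to the enone; only C7 carries a removable hydrogen (C3a is quaternary), so the C6=C7 enone is the sole product and the C7 stereocentre is erased.

Step 12
Reactants: 20 the enone
Product: 22 (1R,3aS,4R,7aS)-4-hydroxy-1-(side chain S)-3a,7-dimethyl-1,2,3,3a,4,7a-hexahydro-5H-inden-5-one (4-OH cis to 3a-CH3), via sodium dienolate 21 (not isolated)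
Conditions: NaN(SiMe3)2, THF, −78 °C; 2-(phenylsulfonyl)-3-phenyloxaziridine, −78 °C; AcOH
Reagents that add atoms: 2-(phenylsulfonyl)-3-phenyloxaziridine, O=S(=O)(N1OC1c1ccccc1)c1ccccc1
Why: Kinetic α'-deprotonation (as for isophorone) and Davis oxaziridine hydroxylation of the enolate on the convex face of the cis-fused bicycle, which places the new hydroxyl cis to the angular methyl.

Step 13
Reactants: 22 the α'-hydroxy enone
Product: 23 (1R,3aS,4R,7aR)-4-hydroxy-6-iodo-1-(side chain S)-3a,7-dimethyl-1,2,3,3a,4,7a-hexahydro-5H-inden-5-one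
Conditions: I2 (3 equiv), pyridine/CH2Cl2 1:1, 23 °C
Reagents that add atoms: iodine, II
Why: Johnson α-iodination of an enone (pyridine conjugate addition, iodination of the enolate, elimination); the isolated exocyclic alkene does not add iodine irreversibly.

Step 14
Reactants: 23 the α-iodo-α'-hydroxy enone
Product: 24 (1R,3aS,4R,5S,7aR)-6-iodo-1-(side chain S)-3a,7-dimethyl-2,3,3a,4,5,7a-hexahydro-1H-indene-4,5-diol (trans-diol)
Conditions: Me4NBH(OAc)3 (5 equiv), MeCN/AcOH 1:1, −25 °C
Reagents that add atoms: none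
Why: Saksena–Evans hydroxyl-directed reduction: the C4 oxygen binds boron and hydride is delivered intramolecularly on that face, so the C5 hydroxyl ends trans to the C4 hydroxyl.

Step 15
Reactants: 24 the trans-diol
Product: 25 (1R,3aS,4R,5S,7aR)-6-iodo-1-(side chain S)-3a,7-dimethyl-2,3,3a,4,5,7a-hexahydro-1H-indene-4,5-diyl diacetate
Conditions: Ac2O, pyridine, DMAP (cat.), CH2Cl2, 23 °C
Reagents that add atoms: acetic anhydride, CC(=O)OC(C)=O
Why: Acylation of both secondary alcohols installs the two acetates of the target before the remaining hydroxyls are unmasked.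

Step 16
Reactants: 25 the diacetate
Product: 26 primary alcohol: 25 with the side chain (5S,6R)-5-(TBS-oxy)-8-hydroxy-6-methyloct-1-en-2-yl
Conditions: HF·pyridine, pyridine, THF, 0 °C
Reagents that add atoms: none
Why: Buffered fluoride cleaves the unhindered primary TBS ether much faster than the secondary one; acetates and vinyl iodide are stable.

Step 17
Reactants: 26 the primary alcohol
Product: 27 aldehyde: 25 with the side chain (5S,6R)-5-(TBS-oxy)-6-methyl-8-oxooct-1-en-2-yl
Conditions: Dess–Martin periodinane, pyridine, CH2Cl2, 0 → 23 °C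
Reagents that add atoms: none
Why: Dess–Martin oxidation gives the aldehyde, which has no α-stereocentre to epimerise.

Step 18
Reactants: 27 the iodo aldehyde
Product: 28 tricyclic (5-6-11) allylic alcohol: the target carrying a TBS ether on the CH(O)–CH(CH3) carbinol, new carbinol S
Conditions: CrCl2 (8 equiv), NiCl2 (2 mol%), DMSO/THF 3:1, 0.002 M, 23 °C
Reagents that add atoms: none
Why: Intramolecular Nozaki–Hiyama–Kishi coupling (nickel-catalysed activation of the vinyl iodide, transmetalation to chromium, addition to the aldehyde) closes the eleven-membered ring across the concave face; the aldehyde should be attacked on the face exposed when the tether carries its methyl and silyloxy groups pseudo-equatorially, which is expected (not proven) to give the S carbinol.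

Step 19
Reactants: 28 the macrocyclic TBS ether
Product: 29 CNP0114864.2
Conditions: HF·pyridine, THF, 0 → 23 °C
Reagents that add atoms: none
Why: Acidic fluoride desilylation frees the last hydroxyl without acetate migration or loss.

**Compound list**
1 | 2-bromoprop-2-en-1-ol | OCC(Br)=C | starting material
2 | triethyl orthoacetate | CC(OCC)(OCC)OCC | starting material
3 | ethyl 4-bromopent-4-enoate | CCOC(=O)CCC(Br)=C | intermediate
4 | 4-bromopent-4-en-1-ol | OCCCC(Br)=C | intermediate
5 | but-3-en-2-yl acetate (racemic) | C=CC(C)OC(C)=O | starting material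
6 | (3R,4S)-7-bromo-3-methylocta-1,7-dien-4-ol | C=C(Br)CC[C@H](O)[C@H](C)C=C | intermediate
7 | 9-[(3R,4S)-7-bromo-4-hydroxy-3-methyloct-7-en-1-yl]-9-borabicyclo[3.3.1]nonane | C=C(Br)CC[C@H](O)[C@H](C)CCB1C2CCCC1CCC2 | intermediate
8 | (3R,4S)-7-bromo-3-methyloct-7-ene-1,4-diol | C=C(Br)CC[C@H](O)[C@H](C)CCO | intermediate
9 | (5S,6R)-2-bromo-5,8-bis(tert-butyldimethylsilyloxy)-6-methyloct-1-ene | C=C(Br)CC[C@H](O[Si](C)(C)C(C)(C)C)[C@H](C)CCO[Si](C)(C)C(C)(C)C | intermediate
10 | (E)-pent-3-en-2-one | C/C=C/C(C)=O | starting material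
11 | triethyl[(3E)-penta-1,3-dien-2-yloxy]silane | C=C(O[Si](CC)(CC)CC)/C=C/C | intermediate
12 | 3-methylcyclopent-2-en-1-one | CC1=CC(=O)CC1 | starting material
13 | (3aR,7S,7aS)-3a,7-dimethyl-5-(triethylsilyloxy)-2,3,3a,4,7,7a-hexahydro-1H-inden-1-one | CC[Si](CC)(CC)OC1=C[C@H](C)[C@@H]2C(=O)CC[C@]2(C)C1 | intermediate
14 | [(5S,6R)-5,8-bis(TBS-oxy)-6-methyloct-1-en-2-yl]lithium | [Li]C(=C)CC[C@H](O[Si](C)(C)C(C)(C)C)[C@H](C)CCO[Si](C)(C)C(C)(C)C | intermediate
15 | [(5S,6R)-5,8-bis(TBS-oxy)-6-methyloct-1-en-2-yl]cerium dichloride | Cl[Ce](Cl)C(=C)CC[C@H](O[Si](C)(C)C(C)(C)C)[C@H](C)CCO[Si](C)(C)C(C)(C)C | intermediate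
16 | (1R,3aR,7S,7aS)-1-(side chain S)-3a,7-dimethyl-5-(triethylsilyloxy)-2,3,3a,4,7,7a-hexahydro-1H-inden-1-ol | CC[Si](CC)(CC)OC1=C[C@H](C)[C@@H]2[C@](C(=C)CC[C@H](O[Si](C)(C)C(C)(C)C)[C@H](C)CCO[Si](C)(C)C(C)(C)C)(O)CC[C@]2(C)C1 | intermediate
17 | lithium alkoxide of 16 | CC[Si](CC)(CC)OC1=C[C@H](C)[C@@H]2[C@](C(=C)CC[C@H](O[Si](C)(C)C(C)(C)C)[C@H](C)CCO[Si](C)(C)C(C)(C)C)(O[Li])CC[C@]2(C)C1 | intermediate
18 | methyl carbonate of 16 | CC[Si](CC)(CC)OC1=C[C@H](C)[C@@H]2[C@](C(=C)CC[C@H](O[Si](C)(C)C(C)(C)C)[C@H](C)CCO[Si](C)(C)C(C)(C)C)(OC(=O)OC)CC[C@]2(C)C1 | intermediate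
19 | (1R,3aR,7R,7aR)-1-(side chain S)-3a,7-dimethyl-5-(triethylsilyloxy)-2,3,3a,4,7,7a-hexahydro-1H-indene | CC[Si](CC)(CC)OC1=C[C@H](C)[C@@H]2[C@H](C(=C)CC[C@H](O[Si](C)(C)C(C)(C)C)[C@H](C)CCO[Si](C)(C)C(C)(C)C)CC[C@]2(C)C1 | intermediate
20 | (1R,3aR,7aR)-1-(side chain S)-3a,7-dimethyl-1,2,3,3a,4,7a-hexahydro-5H-inden-5-one | O=C1C=C(C)[C@@H]2[C@H](C(=C)CC[C@H](O[Si](C)(C)C(C)(C)C)[C@H](C)CCO[Si](C)(C)C(C)(C)C)CC[C@]2(C)C1 | intermediate
21 | sodium C4=C5 dienolate of 20 | [Na]OC=1C=C(C)[C@@H]2[C@H](C(=C)CC[C@H](O[Si](C)(C)C(C)(C)C)[C@H](C)CCO[Si](C)(C)C(C)(C)C)CC[C@]2(C)C=1 | intermediate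
22 | (1R,3aS,4R,7aS)-4-hydroxy-1-(side chain S)-3a,7-dimethyl-1,2,3,3a,4,7a-hexahydro-5H-inden-5-one | C1=C(C)[C@@H]2[C@H](C(=C)CC[C@H](O[Si](C)(C)C(C)(C)C)[C@H](C)CCO[Si](C)(C)C(C)(C)C)CC[C@]2(C)[C@@H](O)C1=O | intermediate
23 | (1R,3aS,4R,7aR)-4-hydroxy-6-iodo-1-(side chain S)-3a,7-dimethyl-1,2,3,3a,4,7a-hexahydro-5H-inden-5-one | IC1=C(C)[C@@H]2[C@H](C(=C)CC[C@H](O[Si](C)(C)C(C)(C)C)[C@H](C)CCO[Si](C)(C)C(C)(C)C)CC[C@]2(C)[C@@H](O)C1=O | intermediate
24 | (1R,3aS,4R,5S,7aR)-6-iodo-1-(side chain S)-3a,7-dimethyl-2,3,3a,4,5,7a-hexahydro-1H-indene-4,5-diol | IC1=C(C)[C@@H]2[C@H](C(=C)CC[C@H](O[Si](C)(C)C(C)(C)C)[C@H](C)CCO[Si](C)(C)C(C)(C)C)CC[C@]2(C)[C@@H](O)[C@@H]1O | intermediate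
25 | 4,5-diacetate of 24 | IC1=C(C)[C@@H]2[C@H](C(=C)CC[C@H](O[Si](C)(C)C(C)(C)C)[C@H](C)CCO[Si](C)(C)C(C)(C)C)CC[C@]2(C)[C@@H](OC(C)=O)[C@@H]1OC(C)=O | intermediate
26 | 25 with side chain (5S,6R)-5-(TBS-oxy)-8-hydroxy-6-methyloct-1-en-2-yl | IC1=C(C)[C@@H]2[C@H](C(=C)CC[C@H](O[Si](C)(C)C(C)(C)C)[C@H](C)CCO)CC[C@]2(C)[C@@H](OC(C)=O)[C@@H]1OC(C)=O | intermediate
27 | 25 with side chain (5S,6R)-5-(TBS-oxy)-6-methyl-8-oxooct-1-en-2-yl | IC1=C(C)[C@@H]2[C@H](C(=C)CC[C@H](O[Si](C)(C)C(C)(C)C)[C@H](C)CC=O)CC[C@]2(C)[C@@H](OC(C)=O)[C@@H]1OC(C)=O | intermediate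
28 | TBS ether of the target at the CH(O)–CH(CH3) carbinol, allylic OH free | C=C1CC[C@H](O[Si](C)(C)C(C)(C)C)[C@H](C)C[C@H](O)C2=C(C)[C@@H]3[C@H]1CC[C@]3(C)[C@@H](OC(C)=O)[C@@H]2OC(C)=O | intermediate
29 | CNP0114864.2 | C=C1CC[C@H](O)[C@H](C)C[C@H](O)C2=C(C)[C@@H]3[C@H]1CC[C@]3(C)[C@@H](OC(C)=O)[C@@H]2OC(C)=O | target

**Totals and risks**

Total step count: 19. Longest linear sequence: 17 steps (steps 1–5, then 8–19). The core branch is 14 steps (6, 7, 8–19).

Three steps most likely to fail:

Step 7 (proposed asymmetric Diels–Alder; the β-methyl enone may be too unreactive or poorly selective). Fallback with known chemistry, setting out from 12 and coming back at 13: Hosomi–Sakurai allylation of 12 (allyltrimethylsilane, TiCl4, CH2Cl2, −78 °C) gives racemic 3-allyl-3-methylcyclopentan-1-one F1. Ozonolysis (O3, then PPh3) gives racemic 2-(1-methyl-3-oxocyclopentyl)acetaldehyde F2. Addition of 1-propynylmagnesium bromide at −78 °C to the aldehyde in preference to the ketone gives the propargylic alcohol 3-(2-hydroxypent-3-yn-1-yl)-3-methylcyclopentan-1-one F3, and MnO2 oxidises it to the ynone 3-methyl-3-(2-oxopent-3-yn-1-yl)cyclopentan-1-one F4. Cs2CO3 in MeCN closes the six-membered ring by 6-endo-dig intramolecular Michael addition of the cyclopentanone enolate (thermodynamic cis fusion) to give (3aR,7aR)-3a,7-dimethyl-2,3,3a,4-tetrahydro-1H-indene-1,5(7aH)-dione F5. This is formed as the racemate and resolved by preparative chromatography on a chiral stationary phase. RhCl(PPh3)3-catalysed 1,4-hydrosilylation of the enone with Et3SiH (the saturated ketone reacts more slowly; the C7 epimer ratio is immaterial) returns to 13.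

Step 10 (palladium–formate reduction; risk of hydride delivery to the CH2 terminus, diene formation, or attack of the silyl enol ether on the allyl complex). Fallback with known chemistry, setting out from 16 and coming back at 19: perrhenate-catalysed 1,3-transposition (Ph3SiOReO3 cat., Et2O, −40 °C) moves the hydroxyl to the primary terminus and gives the tetrasubstituted-alkene primary allylic alcohol F6 (E/Z mixture, both converge). Mitsunobu reaction with 2-nitrobenzenesulfonylhydrazide (PPh3, diethyl azodicarboxylate, THF, −30 °C) gives the N-allyl-N-sulfonylhydrazine F7. On warming to 23 °C this eliminates the sulfinate to the allylic diazene F8, which loses N2 by a sigmatropic retro-ene shift (Myers reductive transposition). Hydrogen is delivered to the ring carbon on the convex face and the exocyclic methylene is regenerated, giving 19.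

Step 18 (macrocyclisation; the main risk is the configuration of the new allylic carbinol). Fallback with known chemistry, setting out from 27 and coming back at 28: the Ni/Cr coupling is run without regard to that centre and gives, besides 28, its allylic carbinol epimer F9. The mixture is oxidised with MnO2 to the macrocyclic enone F10. The ketone is then reduced under reagent control with (R)-2-methyl-CBS-oxazaborolidine and catecholborane at −78 °C (the fully substituted alkenyl group is the large substituent, and catecholborane leaves the exocyclic alkene alone), which returns to 28.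

**Further compounds**
F1 | step 7 | rac-3-allyl-3-methylcyclopentan-1-one | C=CCC1(C)CCC(=O)C1
F2 | step 7 | rac-2-(1-methyl-3-oxocyclopentyl)acetaldehyde | O=CCC1(C)CCC(=O)C1
F3 | step 7 | rac-3-(2-hydroxypent-3-yn-1-yl)-3-methylcyclopentan-1-one (carbinol epimers) | CC#CC(O)CC1(C)CCC(=O)C1
F4 | step 7 | rac-3-methyl-3-(2-oxopent-3-yn-1-yl)cyclopentan-1-one | CC#CC(=O)CC1(C)CCC(=O)C1
F5 | step 7 | (3aR,7aR)-3a,7-dimethyl-2,3,3a,4-tetrahydro-1H-indene-1,5(7aH)-dione (after resolution) | O=C1C=C(C)[C@@H]2C(=O)CC[C@]2(C)C1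
F6 | step 10 | primary allylic alcohol: 2-[(3aR,7R,7aS)-3a,7-dimethyl-5-(triethylsilyloxy)-2,3,3a,4,7,7a-hexahydro-1H-inden-1-ylidene] derivative of (5S,6R)-5,8-bis(TBS-oxy)-6-methyloctan-1-ol (E/Z) | CC[Si](CC)(CC)OC1=C[C@H](C)[C@@H]2C(=C(CO)CC[C@H](O[Si](C)(C)C(C)(C)C)[C@H](C)CCO[Si](C)(C)C(C)(C)C)CC[C@]2(C)C1
F7 | step 10 | N-allyl-N-(2-nitrobenzenesulfonyl)hydrazine from F6 (not isolated) | CC[Si](CC)(CC)OC1=C[C@H](C)[C@@H]2C(=C(CN(N)S(=O)(=O)c3ccccc3[N+](=O)[O-])CC[C@H](O[Si](C)(C)C(C)(C)C)[C@H](C)CCO[Si](C)(C)C(C)(C)C)CC[C@]2(C)C1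
F8 | step 10 | allylic diazene from F7 (not isolated) | CC[Si](CC)(CC)OC1=C[C@H](C)[C@@H]2C(=C(CN=N)CC[C@H](O[Si](C)(C)C(C)(C)C)[C@H](C)CCO[Si](C)(C)C(C)(C)C)CC[C@]2(C)C1
F9 | step 18 | allylic carbinol epimer of 28 | C=C1CC[C@H](O[Si](C)(C)C(C)(C)C)[C@H](C)C[C@@H](O)C2=C(C)[C@@H]3[C@H]1CC[C@]3(C)[C@@H](OC(C)=O)[C@@H]2OC(C)=O
F10 | step 18 | macrocyclic enone (ketone in place of the allylic carbinol of 28) | C=C1CC[C@H](O[Si](C)(C)C(C)(C)C)[C@H](C)CC(=O)C2=C(C)[C@@H]3[C@H]1CC[C@]3(C)[C@@H](OC(C)=O)[C@@H]2OC(C)=O
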